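**Plan**

1. Feature: on the benzene ring, the oxygens at C2 and C4 are 1,3-related and are read as a masked cyclohexane-1,3-dione. C1 (oxygen) and C6 (C21 chain) are the two adjacent carbons that a malonate carbon and an enone β-carbon can deliver.
2. Retrosynthesis: remove the O-benzyl group at C1 and the two O-methyl groups, take the arene back to a 4-(benzyloxy)-5-alkylcyclohexane-1,3-dione, then cut C6–C1 and C2–C3. This gives dimethyl 2-(benzyloxy)malonate (C1, C2) and (E)-pentacos-3-en-2-one (C3–C6 plus the chain).
3. Forward: the enone comes from docosan-1-ol (oxidation, Wittig) and the malonate from dimethyl malonate (diazo transfer, O–H insertion into benzyl alcohol). One Michael–Claisen annulation closes the only carbocycle.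
4. Endgame: ester hydrolysis and decarboxylation, iodine–methanol aromatization, O-methylation, hydrogenolysis of the benzyl ether.
5. Stereochemistry: the target has none. The E-alkene of the enone is consumed, and the two sp3 centres formed in the annulation (C1, C6) arise uncontrolled and are erased on aromatization.

Key step: step 5

Assumption: the iodine–methanol aromatization of the unsymmetrical dione 12 is taken to give mainly the monomethyl ether methylated at the less hindered C4 oxygen. Regioisomeric or doubly methylated material formed alongside converges on 15 in step 8.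

**Step 1**
Reactants: 1 docosan-1-ol
Product: 2 docosanal
Conditions: TEMPO (10 mol%), PhI(OAc)2 (1.1 equiv), CH2Cl2, 30 °C
Reagents that add atoms: none
Why: Oxoammonium-mediated oxidation of a primary alcohol stops at the aldehyde in anhydrous CH2Cl2, and gentle warming keeps the waxy C22 alcohol in solution.

**Step 2**
Reactants: 2 docosanal; 3 1-(triphenylphosphoranylidene)propan-2-one
Product: 4 (E)-pentacos-3-en-2-one
Conditions: toluene, 90 °C
Reagents that add atoms: none
Why: Wittig olefination of an unhindered aliphatic aldehyde with the stabilized acetonyl ylide should give the E-enone, the usual outcome for stabilized ylides.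

**Step 3**
Reactants: 5 dimethyl malonate
Product: 6 dimethyl 2-diazomalonate
Conditions: 4-acetamidobenzenesulfonyl azide (1.05 equiv), Et3N, MeCN, 0 °C to rt
Reagents that add atoms: 4-acetamidobenzenesulfonyl azide, CC(=O)Nc1ccc(cc1)S(=O)(=O)N=[N+]=[N-]
Why: Regitz diazo transfer from a sulfonyl azide to the doubly activated methylene of a malonate is standard under amine base.

**Step 4**
Reactants: 6 dimethyl 2-diazomalonate; 7 benzyl alcohol
Product: 8 dimethyl 2-(benzyloxy)malonate
Conditions: Rh2(OAc)4 (1 mol%), 7 (1.2 equiv), CH2Cl2, reflux, slow addition of 6
Reagents that add atoms: none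
Why: The diazomalonate is decomposed to an electrophilic divalent-rhodium carbenoid that inserts into the O–H bond of the alcohol through an oxonium ylide and proton shift (carbenoid O–H insertion), and slow addition suppresses carbene dimerization.

**Step 5**
Reactants: 4 (E)-pentacos-3-en-2-one; 8 dimethyl 2-(benzyloxy)malonate
Product: 10 methyl 1-(benzyloxy)-6-heneicosyl-2,4-dioxocyclohexane-1-carboxylate, via acyclic Michael adduct 9 (not isolated)
Conditions: NaOMe (1.3 equiv), MeOH–THF, reflux; then cold 1 M HCl
Reagents that add atoms: none
Why: Methoxide deprotonates 8, whose soft, doubly stabilized anion adds 1,4 to enone 4 to forge C6–C1 and give adduct 9; enolate equilibration then places the charge on the terminal methyl group, which attacks one of the two equivalent ester carbonyls and expels methoxide to forge C2–C3. The closest known reaction is the Michael–Claisen annulation of malonates, 2-substituted ones included, with alkylidene acetones, the classical entry to 5-alkylcyclohexane-1,3-diones and alkylresorcinols. The single ring closes in a 6-exo-trig mode, the enolate carbon attacking an ester carbonyl whose C=O lies outside the forming ring. The two new stereocentres (C1 and C6) are under no control and should form as a diastereomer mixture, which is acceptable because both become sp2 carbons in step 7. The step needs 1,4- over 1,2-addition, secured by the stabilized donor and the reversibility of any carbonyl adduct, and closure through the methyl and not the methylene enolate, secured because only the methyl carbon reaches an ester through a six-membered transition state. Reversal of the congested Michael step is tolerated because the cyclized product is drained off as the sodium enolate of the 1,3-dione (deprotonation at C3), and the THF co-solvent keeps the long-chain enone dissolved.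

**Step 6**
Reactants: 10 methyl 1-(benzyloxy)-6-heneicosyl-2,4-dioxocyclohexane-1-carboxylate
Product: 12 4-(benzyloxy)-5-heneicosylcyclohexane-1,3-dione, via free β-keto acid 11 (not isolated)
Conditions: NaOH (4 equiv), H2O–MeOH–THF, reflux; then 2 M HCl to pH 2, 40 °C
Reagents that add atoms: none
Why: Saponification of the methyl ester takes place while the dione sits as its enolate, which shields C2 from retro-Claisen attack, and on acidification the β-keto acid loses CO2 through the usual cyclic transition state (classical hydrolysis–decarboxylation after a malonate annulation).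

**Step 7**
Reactants: 12 4-(benzyloxy)-5-heneicosylcyclohexane-1,3-dione
Product: 14 2-(benzyloxy)-3-heneicosyl-5-methoxyphenol, via vinylogous methyl ester 13 (not isolated)
Conditions: I2 (2.2 equiv), MeOH, reflux; aq. Na2S2O3 work-up
Reagents that add atoms: methanol, CO
Why: Iodine in methanol is an established oxidative aromatization of cyclohexane-1,3-diones, in which acid-catalysed enol ether formation at the less hindered oxygen, iodination at the enol stage, loss of HI and tautomerization should deliver the 3-methoxyphenol with the C1 benzyl ether as a spectator.

**Step 8**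
Reactants: 14 2-(benzyloxy)-3-heneicosyl-5-methoxyphenol
Product: 15 2-(benzyloxy)-1-heneicosyl-3,5-dimethoxybenzene
Conditions: MeI (3 equiv), K2CO3, acetone, reflux
Reagents that add atoms: iodomethane, CI
Why: Williamson O-methylation of the phenoxide is routine and brings any regioisomeric monomethyl ether from step 7 to the same fully methylated arene.

**Step 9**
Reactants: 15 2-(benzyloxy)-1-heneicosyl-3,5-dimethoxybenzene
Product: 16 6-n-heneicosyl-2,4-dimethoxyphenol
Conditions: H2 (1 atm), Pd/C (10 wt%), EtOAc–EtOH, rt
Reagents that add atoms: none
Why: Catalytic hydrogenolysis cleaves the aryl benzyl ether selectively, since the methyl ethers and the saturated chain offer nothing else to reduce.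

**Compound list**

1 | docosan-1-ol | CCCCCCCCCCCCCCCCCCCCCCO | starting material
2 | docosanal | CCCCCCCCCCCCCCCCCCCCCC=O | intermediate
3 | 1-(triphenylphosphoranylidene)propan-2-one | CC(=O)C=P(c1ccccc1)(c1ccccc1)c1ccccc1 | starting material
4 | (E)-pentacos-3-en-2-one | CCCCCCCCCCCCCCCCCCCCC/C=C/C(C)=O | intermediate
5 | dimethyl malonate | COC(=O)CC(=O)OC | starting material
6 | dimethyl 2-diazomalonate | COC(=O)C(=[N+]=[N-])C(=O)OC | intermediate
7 | benzyl alcohol | OCc1ccccc1 | starting material
8 | dimethyl 2-(benzyloxy)malonate | COC(=O)C(OCc1ccccc1)C(=O)OC | intermediate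
9 | dimethyl 2-(benzyloxy)-2-(2-oxopentacosan-4-yl)malonate (racemic, not isolated) | CCCCCCCCCCCCCCCCCCCCCC(CC(C)=O)C(OCc1ccccc1)(C(=O)OC)C(=O)OC | intermediate
10 | methyl 1-(benzyloxy)-6-heneicosyl-2,4-dioxocyclohexane-1-carboxylate (diastereomer mixture) | CCCCCCCCCCCCCCCCCCCCCC1CC(=O)CC(=O)C1(OCc2ccccc2)C(=O)OC | intermediate
11 | 1-(benzyloxy)-6-heneicosyl-2,4-dioxocyclohexane-1-carboxylic acid (diastereomer mixture, not isolated) | CCCCCCCCCCCCCCCCCCCCCC1CC(=O)CC(=O)C1(OCc2ccccc2)C(=O)O | intermediate
12 | 4-(benzyloxy)-5-heneicosylcyclohexane-1,3-dione (diastereomer mixture) | CCCCCCCCCCCCCCCCCCCCCC1CC(=O)CC(=O)C1OCc2ccccc2 | intermediate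
13 | 6-(benzyloxy)-5-heneicosyl-3-methoxycyclohex-2-en-1-one (diastereomer mixture, not isolated) | CCCCCCCCCCCCCCCCCCCCCC1CC(OC)=CC(=O)C1OCc2ccccc2 | intermediate
14 | 2-(benzyloxy)-3-heneicosyl-5-methoxyphenol | CCCCCCCCCCCCCCCCCCCCCc1cc(OC)cc(O)c1OCc2ccccc2 | intermediate
15 | 2-(benzyloxy)-1-heneicosyl-3,5-dimethoxybenzene | CCCCCCCCCCCCCCCCCCCCCc1cc(OC)cc(OC)c1OCc2ccccc2 | intermediate
16 | 6-n-heneicosyl-2,4-dimethoxyphenol | CCCCCCCCCCCCCCCCCCCCCc1cc(OC)cc(OC)c1O | target

**Step count**

Total steps: 9. Longest linear sequence: 7 steps (steps 1, 2, 5, 6, 7, 8, 9 from docosan-1-ol; the malonate branch, steps 3 and 4, joins at step 5 and is equally long).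

**Steps most likely to fail**

1. Step 5. Reversal of the congested conjugate addition and base-induced self-condensation of the enone may outrun ring closure. The fallback sets out from 4 and returns at 12, forming the same two bonds irreversibly and in two stages. Purchased methyl 2-(benzyloxy)acetate F1 is converted with lithium diisopropylamide and Me3SiCl in THF at −78 °C into its silyl ketene acetal {[2-(benzyloxy)-1-methoxyethenyl]oxy}trimethylsilane F2. F2 undergoes a Mukaiyama–Michael addition to 4 (TiCl4, CH2Cl2, −78 °C, aqueous work-up) to give the keto ester methyl 2-(benzyloxy)-3-(2-oxopropyl)tetracosanoate F3 (C6–C1 bond). Treatment of F3 with KOtBu in THF then closes the ring by intramolecular Claisen condensation of the methyl ketone enolate onto the ester (C2–C3 bond) and delivers dione 12 directly, so step 6 is no longer needed.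

2. Step 7. Acid-driven loss of benzyl alcohol from C1 (aromatization without oxidation), cleavage of the benzyl ether by the hydrogen iodide released, or ring iodination of the electron-rich product may compete with the oxidative pathway. The fallback sets out from 12 and returns at 14 under non-acidic dehydrogenation conditions. Dione 12 is converted into the isolated vinylogous ester 13 (MeOH, catalytic TsOH, molecular sieves). Kinetic deprotonation of 13 at C1 of the target numbering with lithium diisopropylamide in THF at −78 °C and trapping with PhSeCl gives 6-(benzyloxy)-5-heneicosyl-3-methoxy-6-(phenylselanyl)cyclohex-2-en-1-one F4. Oxidation of F4 with H2O2 and pyridine in CH2Cl2 at 0 °C triggers selenoxide syn-elimination toward C6, and the resulting dienone tautomerizes to phenol 14.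

3. Step 6. Hydroxide attack at the hindered quaternary ester may be slow enough for retro-Claisen ring opening under hot alkali to compete. The fallback sets out from 10 and returns at 12 by a dealkylative route that never touches the acyl carbon. Under Krapcho conditions (LiCl, wet DMSO, 150 °C) chloride attacks the ester methyl group in an SN2 step, and the carboxylate so formed loses CO2 to give 12 in one operation. No new compound is made.

**Further compounds**

F1 | step 5 | methyl 2-(benzyloxy)acetate (purchased) | COC(=O)COCc1ccccc1
F2 | step 5 | {[2-(benzyloxy)-1-methoxyethenyl]oxy}trimethylsilane (E/Z mixture) | COC(O[Si](C)(C)C)=COCc1ccccc1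
F3 | step 5 | methyl 2-(benzyloxy)-3-(2-oxopropyl)tetracosanoate (diastereomer mixture) | CCCCCCCCCCCCCCCCCCCCCC(CC(C)=O)C(OCc1ccccc1)C(=O)OC
F4 | step 7 | 6-(benzyloxy)-5-heneicosyl-3-methoxy-6-(phenylselanyl)cyclohex-2-en-1-one (diastereomer mixture) | CCCCCCCCCCCCCCCCCCCCCC1CC(OC)=CC(=O)C1(OCc2ccccc2)[Se]c2ccccc2
F0 | step 6 | none | none
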